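A small charge of Z, the dusk run, had turned 57.1 % of itself into L by 19 min, and I wanted that same share for the autumn charge.

| flask | Z | G | time |
|---|---|---|---|
| midnight | 300 mM | 450 mM |  |
| dusk | 120 mM | 270 mM |  |
| noon | 900 mM | 450 mM |  |
| autumn | 99.0 mM | 230 mM | 19 min |

| run | time / min | [L] / mM |
|---|---|---|
| midnight run | 0.84 | 34.4 |
| midnight run | 2.6 | 83.3 |
| midnight run | 4.9 | 120.1 |
| midnight run | 7.8 | 148.9 |
| midnight run | 11 | 165.1 |
| midnight run | 15 | 174.0 |
| midnight run | 19 | 176.5 |
| dusk run | 0.84 | 12.0 |
| dusk run | 2.6 | 26.6 |
| dusk run | 4.9 | 42.3 |
| dusk run | 7.8 | 52.9 |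
| dusk run | 11 | 61.0 |
| dusk run | 15 | 67.3 |
| dusk run | 19 | 68.5 |
| noon run | 0.84 | 94.2 |
| noon run | 2.6 | 220.5 |
| noon run | 4.9 | 296.7 |
| noon run | 7.8 | 328.8 |
| noon run | 11 | 331.6 |
| noon run | 15 | 331.6 |
| noon run | 19 | 332.8 |

(scatter of a reading: 0.9 mM)

* the power of [G] that the first rate follows, about the charge of the midnight run; measure it at two percent of Z made into L
* the power of [Z] that the first rate follows, about the charge of the midnight run; measure it at two percent of Z made into L (one fixed amount of L, the same in the runs compared)
* L in the autumn run at 19 min, as a share of the Z charged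

- Overall: Z + G -> L.
- Constant volume, constant temperature.
- The analysis sees a species whether free or bound.
- "The second partner" is G.
- An order is taken over about fifteen percent of the charge, up and down.

I reckoned with two times. The first was the lifetime of Z, the charge divided by the pace of the first reading: 7.33 min in the midnight run and 8.03 min in the noon run, although Z went from 300 mM to 900 mM, so a lifetime was a fair unit. In the dusk run, it read 8.40 min.

The second time was needed because the noon run stood at 331.6 mM at 11 min and 332.8 mM at 19 min, with L at 37.0 % of the Z charged. I therefore took G as the limiting reagent and called the second time its working span.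

Their ratio is the count, the number of Z lifetimes a run gets through by 19 min, the logarithm of the Z charged over the Z charged less the L read. It read 0.846 in the dusk run, 0.888 in the midnight run and 0.462 in the noon run.

Between the dusk and midnight runs, both charges changed widely, yet the count moved by only 0.0420. The autumn charges are 0.825 and 0.852 of the dusk charges, so I carried the dusk count over and committed to a share of 57.1 %.

The forecast gave 53.5 % (50 % to 57 %), below my share, with powers of 0.3 in G and 0.95 in Z, reasoning that “G runs out before 19 min at roughly 53–54% of Z”.

The autumn flask gave 57.0 % at 19 min, with powers of 0.56 in G and 1.0 in Z, by these steps: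

    Z + G → L (1.728 /M/min)
    L + G → X (0.4608 /M/min)
    2 G ⇌ G2, settled at all times (24.70 /M)
    2 G → Ky (2.292 /M/min)

In the dusk run the L made came to half of the Z charged at 10.3 min, a count of 0.693. The autumn share at 19 min is a count of 0.843, against the 0.846 read in the dusk run at 19 min.

The readings were generated by integration for substances that don't exist; the scatter is artificial.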